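## Retrosynthetic overview

1. The (E)-styryl C=C bond is cut by a Horner–Wadsworth–Emmons disconnection into a quaternary cyclohexenecarbaldehyde (carrying the 6-coumarinyl group) and a (7-methoxycoumarin-8-yl)methylphosphonate made from umbelliferone.
2. The quaternary centre comes from α-methylation of the ring aldehyde enolate, with CH3 entering anti to the neighbouring aryl group.
3. The cyclohexene is closed by ring-closing metathesis of a diene aldehyde (vinyl and isopropenyl ends).
4. The diene aldehyde comes from an iridium/amine-catalysed enantioselective α-allylation of 5-methylhex-5-enal with a racemic coumarinyl vinyl carbinol, which sets the benzylic centre.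
5. Ring order: the two coumarin lactones first (one by Wittig/lactonisation, one bought as umbelliferone), the carbocycle last.

Assumption: the (R)-configured phosphoramidite–olefin ligand, (R)-N-(dinaphtho[2,1-d:1′,2′-f][1,3,2]dioxaphosphepin-4-yl)dibenzo[b,f]azepine, is taken to give the (3S) benzylic centre of the allylation product; the sense is checked on the first run and the (S)-ligand is used instead if it is opposite, with nothing else changed.

## Route

**Fragment A (steps 1–4)**

Step 1
Reactants: 1 2-hydroxy-4-methoxybenzaldehyde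
Product: 2 5-bromo-2-hydroxy-4-methoxybenzaldehyde
Conditions: Br2 (1.05 equiv), AcOH, 20 °C
Reagents that add atoms: bromine (BrBr)
Why: Electrophilic aromatic bromination, regioselective because C-5 is para to the free hydroxyl group and ortho to the methoxy group and is the least hindered activated position.

Step 2
Reactants: 2 5-bromo-2-hydroxy-4-methoxybenzaldehyde
Product: 5 6-bromo-7-methoxy-2H-chromen-2-one, via E-hydroxycinnamate ester 3 (not isolated), via Z-hydroxycinnamate ester 4 (not isolated)
Conditions: Ph3P=CHCO2Et (1.2 equiv), PhNEt2, 210 °C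
Reagents that add atoms: ethyl (triphenylphosphoranylidene)acetate (CCOC(=O)C=P(c1ccccc1)(c1ccccc1)c1ccccc1)
Why: Wittig olefination of the salicylaldehyde followed in the same pot by thermal E-to-Z isomerisation and lactonisation of the 2-hydroxycinnamate, the classical coumarin synthesis in refluxing N,N-diethylaniline.

Step 3
Reactants: 5 6-bromo-7-methoxy-2H-chromen-2-one
Product: 6 7-methoxy-2-oxo-2H-chromene-6-carbaldehyde
Conditions: Pd(OAc)2 (1 mol %), nBuP(1-adamantyl)2 (3 mol %), CO/H2 (1:1, 5 bar), Me2NCH2CH2NMe2 (0.75 equiv), toluene, 100 °C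
Reagents that add atoms: carbon monoxide ([C-]#[O+])
Why: Palladium-catalysed reductive carbonylation of the aryl bromide, a neutral formylation in which the bulky electron-rich phosphine drives oxidative addition of the electron-rich bromide and the lactone is left alone.

Step 4
Reactants: 6 7-methoxy-2-oxo-2H-chromene-6-carbaldehyde
Product: 7 racemic 6-(1-hydroxyprop-2-en-1-yl)-7-methoxy-2H-chromen-2-one
Conditions: CH2=CHMgBr (1.1 equiv), THF, −78 °C; aq. NH4Cl at −78 °C
Reagents that add atoms: vinylmagnesium bromide (C=C[Mg]Br)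
Why: Grignard 1,2-addition, chemoselective at −78 °C for the aldehyde over the far less electrophilic lactone, the new carbinol centre being left racemic on purpose because it is ionised in step 7.

**Fragment B (steps 5–6)**

Step 5
Reactants: 8 ethyl 5-oxohexanoate
Product: 9 ethyl 5-methylhex-5-enoate
Conditions: Ph3PCH3Br (1.2 equiv), KOtBu (1.15 equiv), THF, 0 → 20 °C
Reagents that add atoms: methyltriphenylphosphonium bromide (C[P+](c1ccccc1)(c1ccccc1)c1ccccc1.[Br-])
Why: Wittig methylenation, chemoselective for the ketone over the ester with the preformed non-stabilised ylide.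

Step 6
Reactants: 9 ethyl 5-methylhex-5-enoate
Product: 11 5-methylhex-5-enal, via aluminium hemiacetal 10 (not isolated)
Conditions: iBu2AlH (1.05 equiv), CH2Cl2, −78 °C; MeOH, then aq. KNaC4H4O6
Reagents that add atoms: none
Why: Partial reduction of the ester by one equivalent of hydride at −78 °C, where the tetrahedral aluminium hemiacetal is stable and releases the aldehyde only on work-up.

**Union and key steps (steps 7–9)**

Step 7
Reactants: 7 racemic 6-(1-hydroxyprop-2-en-1-yl)-7-methoxy-2H-chromen-2-one; 11 5-methylhex-5-enal (3 equiv)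
Product: 12 (2S,3S)-3-(7-methoxy-2-oxo-2H-chromen-6-yl)-2-(3-methylbut-3-en-1-yl)pent-4-enal
Conditions: [Ir(cod)Cl]2 (3 mol %), (R)-phosphoramidite–olefin ligand (12 mol %), (R)-2-[bis(3,5-bis(trifluoromethyl)phenyl)(trimethylsilyloxy)methyl]pyrrolidine (15 mol %), ZnBr2 (7.5 mol %), ClCH2CH2Cl, 25 °C
Reagents that add atoms: none
Why: Stereodivergent dual catalysis merging iridium-catalysed enantioselective allylic substitution with enamine catalysis, in which the chiral iridium π-allyl complex formed from the racemic carbinol by loss of water is attacked at its benzylic terminus from one face to set the (3S) centre while the chiral enamine sets C-2 as (2S), a centre that is erased again in step 9.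

Step 8
Reactants: 12 (2S,3S)-3-(7-methoxy-2-oxo-2H-chromen-6-yl)-2-(3-methylbut-3-en-1-yl)pent-4-enal
Product: 13 (1S,2S)-2-(7-methoxy-2-oxo-2H-chromen-6-yl)-4-methylcyclohex-3-ene-1-carbaldehyde (trans)
Conditions: RuCl2(=CHPh)(PCy3)(H2IMes) (second-generation Grubbs catalyst, 3 mol %), CH2Cl2 (0.01 M), 40 °C
Reagents that add atoms: none
Why: Ring-closing metathesis of the monosubstituted and the 1,1-disubstituted alkene closes the six-membered ring and forms its trisubstituted C=C bond with loss of ethene, both stereocentres being untouched and the electron-poor coumarin C=C bond inert.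

Step 9
Reactants: 13 (1S,2S)-2-(7-methoxy-2-oxo-2H-chromen-6-yl)-4-methylcyclohex-3-ene-1-carbaldehyde
Product: 15 (1R,2R)-2-(7-methoxy-2-oxo-2H-chromen-6-yl)-1,4-dimethylcyclohex-3-ene-1-carbaldehyde, via potassium enolate 14 (not isolated)
Conditions: KN(SiMe3)2 (1.1 equiv), THF, −78 °C; MeI (5 equiv), −78 → 0 °C
Reagents that add atoms: iodomethane (CI)
Why: α-Alkylation of the aldehyde enolate, whose exocyclic double bond pushes the vicinal aryl group pseudoaxial (allylic 1,3-strain) so that iodomethane enters the opposite face, placing CH3 trans and CHO cis to the aryl group (new quaternary centre R) while the benzylic centre is untouched.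

**Fragment C (steps 10–14)**

Step 10
Reactants: 16 7-hydroxy-2H-chromen-2-one (umbelliferone)
Product: 18 7-hydroxy-2-oxo-2H-chromene-8-carbaldehyde, via aldimine 17 (not isolated)
Conditions: (CH2)6N4 (2 equiv), CF3CO2H, 85 °C; then H2O, aq. HCl, 60 °C
Reagents that add atoms: hexamethylenetetramine (C1N2CN3CN1CN(C2)C3); water (O)
Why: Duff ortho-formylation, which with 7-hydroxycoumarin goes to C-8, the ortho position of higher electron density (as in 2-naphthol), through aminomethylation, hydride transfer and hydrolysis of the imine.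

Step 11
Reactants: 18 7-hydroxy-2-oxo-2H-chromene-8-carbaldehyde
Product: 19 7-methoxy-2-oxo-2H-chromene-8-carbaldehyde
Conditions: MeI (1.5 equiv), K2CO3 (1.5 equiv), acetone, 56 °C
Reagents that add atoms: iodomethane (CI)
Why: Williamson O-methylation of the phenol under weakly basic anhydrous conditions that leave the lactone and the aldehyde alone.

Step 12
Reactants: 19 7-methoxy-2-oxo-2H-chromene-8-carbaldehyde
Product: 20 8-(hydroxymethyl)-7-methoxy-2H-chromen-2-one
Conditions: NaBH4 (0.5 equiv), THF/MeOH, 0 °C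
Reagents that add atoms: none
Why: Borohydride reduction, chemoselective at 0 °C for the aryl aldehyde over the coumarin lactone and its conjugated C=C bond.

Step 13
Reactants: 20 8-(hydroxymethyl)-7-methoxy-2H-chromen-2-one
Product: 21 8-(bromomethyl)-7-methoxy-2H-chromen-2-one
Conditions: PBr3 (0.4 equiv), CH2Cl2, 0 → 20 °C
Reagents that add atoms: phosphorus tribromide (BrP(Br)Br)
Why: Conversion of the electron-rich benzylic alcohol into the bromide by nucleophilic substitution on its phosphite ester.

Step 14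
Reactants: 21 8-(bromomethyl)-7-methoxy-2H-chromen-2-one
Product: 23 diethyl [(7-methoxy-2-oxo-2H-chromen-8-yl)methyl]phosphonate, via triethoxyphosphonium bromide 22 (not isolated)
Conditions: P(OEt)3 (3 equiv, neat), 130 °C
Reagents that add atoms: triethyl phosphite (CCOP(OCC)OCC)
Why: Michaelis–Arbuzov reaction of the reactive benzylic bromide, driven by loss of volatile bromoethane.

**Final coupling (step 15)**

Step 15
Reactants: 15 (1R,2R)-2-(7-methoxy-2-oxo-2H-chromen-6-yl)-1,4-dimethylcyclohex-3-ene-1-carbaldehyde; 23 diethyl [(7-methoxy-2-oxo-2H-chromen-8-yl)methyl]phosphonate (1.5 equiv)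
Product: 26 7-methoxy-6-[(1S,6S)-6-[(E)-2-(7-methoxy-2-oxo-2H-chromen-8-yl)ethenyl]-3,6-dimethylcyclohex-2-en-1-yl]-2H-chromen-2-one, via potassium phosphonate carbanion 24 (not isolated), via oxidophosphonate adduct 25 (not isolated)
Conditions: KN(SiMe3)2 (1.45 equiv), 18-crown-6, THF, −78 °C; then 15, −78 → 25 °C
Reagents that add atoms: none
Why: Horner–Wadsworth–Emmons olefination of the non-enolisable aldehyde with the benzylic phosphonate carbanion, which gives the thermodynamically favoured E-alkene through reversible addition and syn elimination of phosphate, with no stereocentre touched.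

## Compound list

1 | 2-hydroxy-4-methoxybenzaldehyde | COc1ccc(C=O)c(O)c1 | starting material
2 | 5-bromo-2-hydroxy-4-methoxybenzaldehyde | COc1cc(O)c(C=O)cc1Br | intermediate
3 | ethyl (E)-3-(5-bromo-2-hydroxy-4-methoxyphenyl)prop-2-enoate (not isolated) | CCOC(=O)/C=C/c1cc(Br)c(OC)cc1O | intermediate
4 | ethyl (Z)-3-(5-bromo-2-hydroxy-4-methoxyphenyl)prop-2-enoate (not isolated) | CCOC(=O)/C=C\c1cc(Br)c(OC)cc1O | intermediate
5 | 6-bromo-7-methoxy-2H-chromen-2-one | COc1cc2oc(=O)ccc2cc1Br | intermediate
6 | 7-methoxy-2-oxo-2H-chromene-6-carbaldehyde | COc1cc2oc(=O)ccc2cc1C=O | intermediate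
7 | racemic 6-(1-hydroxyprop-2-en-1-yl)-7-methoxy-2H-chromen-2-one | COc1cc2oc(=O)ccc2cc1C(O)C=C | intermediate
8 | ethyl 5-oxohexanoate | CCOC(=O)CCCC(C)=O | starting material
9 | ethyl 5-methylhex-5-enoate | CCOC(=O)CCCC(C)=C | intermediate
10 | diisobutylaluminium hemiacetal of 9 (not isolated) | CCOC(CCCC(C)=C)O[Al](CC(C)C)CC(C)C | intermediate
11 | 5-methylhex-5-enal | O=CCCCC(C)=C | intermediate
12 | (2S,3S)-3-(7-methoxy-2-oxo-2H-chromen-6-yl)-2-(3-methylbut-3-en-1-yl)pent-4-enal | COc1cc2oc(=O)ccc2cc1[C@@H](C=C)[C@@H](C=O)CCC(C)=C | intermediate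
13 | (1S,2S)-2-(7-methoxy-2-oxo-2H-chromen-6-yl)-4-methylcyclohex-3-ene-1-carbaldehyde (aryl and CHO trans) | COc1cc2oc(=O)ccc2cc1[C@H]1C=C(C)CC[C@@H]1C=O | intermediate
14 | potassium enolate of 13 (not isolated) | COc1cc2oc(=O)ccc2cc1[C@H]1C=C(C)CCC1=C[O-].[K+] | intermediate
15 | (1R,2R)-2-(7-methoxy-2-oxo-2H-chromen-6-yl)-1,4-dimethylcyclohex-3-ene-1-carbaldehyde (aryl and CHO cis, aryl and CH3 trans) | COc1cc2oc(=O)ccc2cc1[C@H]1C=C(C)CC[C@@]1(C)C=O | intermediate
16 | 7-hydroxy-2H-chromen-2-one (umbelliferone) | Oc1ccc2ccc(=O)oc2c1 | starting material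
17 | 7-hydroxy-8-(iminomethyl)-2H-chromen-2-one (not isolated) | N=Cc1c(O)ccc2ccc(=O)oc12 | intermediate
18 | 7-hydroxy-2-oxo-2H-chromene-8-carbaldehyde | O=Cc1c(O)ccc2ccc(=O)oc12 | intermediate
19 | 7-methoxy-2-oxo-2H-chromene-8-carbaldehyde | COc1ccc2ccc(=O)oc2c1C=O | intermediate
20 | 8-(hydroxymethyl)-7-methoxy-2H-chromen-2-one | COc1ccc2ccc(=O)oc2c1CO | intermediate
21 | 8-(bromomethyl)-7-methoxy-2H-chromen-2-one | COc1ccc2ccc(=O)oc2c1CBr | intermediate
22 | triethoxy[(7-methoxy-2-oxo-2H-chromen-8-yl)methyl]phosphonium bromide (not isolated) | CCO[P+](OCC)(OCC)Cc1c(OC)ccc2ccc(=O)oc12.[Br-] | intermediate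
23 | diethyl [(7-methoxy-2-oxo-2H-chromen-8-yl)methyl]phosphonate | CCOP(=O)(OCC)Cc1c(OC)ccc2ccc(=O)oc12 | intermediate
24 | potassium carbanion of 23 (not isolated) | CCOP(=O)(OCC)[CH-]c1c(OC)ccc2ccc(=O)oc12.[K+] | intermediate
25 | potassium β-oxidophosphonate adduct of 15 and 24 (not isolated, mixture at the two new centres) | COc1cc2oc(=O)ccc2cc1[C@H]1C=C(C)CC[C@@]1(C)C([O-])C(c1c(OC)ccc2ccc(=O)oc12)P(=O)(OCC)OCC.[K+] | intermediate
26 | 7-methoxy-6-[(1S,6S)-6-[(E)-2-(7-methoxy-2-oxo-2H-chromen-8-yl)ethenyl]-3,6-dimethylcyclohex-2-en-1-yl]-2H-chromen-2-one | COc1cc2oc(=O)ccc2cc1[C@H]1C=C(C)CC[C@@]1(C)/C=C/c1c(OC)ccc2ccc(=O)oc12 | target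

## Step count and risks

Total step count: 15.
Longest linear sequence: 8 steps (1, 2, 3, 4, 7, 8, 9, 15). The other branches are steps 5–6 (two steps) and steps 10–14 (five steps).

**Step 7 (dual-catalytic allylation).** The lactone-bearing, electron-rich carbinol is an untested substrate, and regio- and enantiocontrol carry the whole absolute configuration.
Fallback: it sets out from 7 and 9 and comes back to the route at 13. Compound 7 is isomerised by 1,3-transposition (Ph3SiOReO3, 1 mol %, Et2O, 0 °C) to the linear alcohol (E)-6-(3-hydroxyprop-1-en-1-yl)-7-methoxy-2H-chromen-2-one F1, and 9 is saponified (LiOH, THF/H2O) to 5-methylhex-5-enoic acid F2. Carbodiimide coupling of the two (dicyclohexylcarbodiimide, 4-dimethylaminopyridine, CH2Cl2) gives (E)-3-(7-methoxy-2-oxo-2H-chromen-6-yl)prop-2-en-1-yl 5-methylhex-5-enoate F3. Corey's boron-mediated enantioselective Ireland–Claisen rearrangement then gives (2S,3S)-3-(7-methoxy-2-oxo-2H-chromen-6-yl)-2-(3-methylbut-3-en-1-yl)pent-4-enoic acid F4; the reagent is (4R,5R)-2-bromo-4,5-diphenyl-1,3-bis[3,5-bis(trifluoromethyl)phenylsulfonyl]-1,3,2-diazaborolidine or its enantiomer with a tertiary amine, −78 → −20 °C, and the reagent enantiomer and enolisation conditions are fixed by a test run. Ring-closing metathesis with the same ruthenium catalyst gives (1S,2S)-2-(7-methoxy-2-oxo-2H-chromen-6-yl)-4-methylcyclohex-3-ene-1-carboxylic acid F5. BH3·SMe2 (THF, 0 °C) reduces the acid in the presence of the lactone to 6-[(1S,6S)-6-(hydroxymethyl)-3-methylcyclohex-2-en-1-yl]-7-methoxy-2H-chromen-2-one F6, and Dess–Martin oxidation (CH2Cl2, 20 °C) returns 13.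

**Step 9 (enolate methylation).** O-methylation, incomplete facial selectivity and attack of base on the lactone can each erode the yield. Any O-methyl enol ether can be hydrolysed back to 13 and recycled.
Fallback: it sets out from 9 and 7 and comes back at 15, building the quaternary centre under catalyst control before the ring is closed. Compound 9 is α-methylated (LiN(iPr)2, MeI, THF, −78 °C) to racemic ethyl 2,5-dimethylhex-5-enoate F7, which is reduced (iBu2AlH, CH2Cl2, −78 °C) to racemic 2,5-dimethylhex-5-enal F8. F8 and 7 are joined by the branched-aldehyde variant of the dual catalysis ([Ir(cod)Cl]2, the same (R)-ligand, a cinchona-derived primary amine such as 9-amino-9-deoxy-epi-quinine, Cl3CCO2H, ClCH2CH2Cl, 25 °C) to give (2R,3R)-3-(7-methoxy-2-oxo-2H-chromen-6-yl)-2-methyl-2-(3-methylbut-3-en-1-yl)pent-4-enal F9. Control of the quaternary centre by the amine is expected to be only moderate for a dialkyl aldehyde, so the minor diastereomer is removed by chromatography. Ring-closing metathesis of F9 with the same ruthenium catalyst gives 15 directly.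

**Step 15 (Horner–Wadsworth–Emmons coupling).** The aldehyde is neopentyl-type and flanked by the aryl-bearing carbon, and both partners carry a base-labile lactone.
Fallback: it sets out from 15 and 16 and comes back at 26 by a coupling that needs no carbanion. Compound 15 is methylenated (Ph3PCH3Br, KN(SiMe3)2, THF, 0 °C) to 6-[(1S,6S)-6-ethenyl-3,6-dimethylcyclohex-2-en-1-yl]-7-methoxy-2H-chromen-2-one F10. Compound 16 is iodinated at C-8 (I2, KI, aq. NH3, 20 °C) to 7-hydroxy-8-iodo-2H-chromen-2-one F11 and O-methylated (MeI, K2CO3, acetone) to 8-iodo-7-methoxy-2H-chromen-2-one F12. Mizoroki–Heck coupling of F10 with F12 (Pd(OAc)2 10 mol %, P(o-tolyl)3, Et3N, DMF, 100 °C) gives 26. No regioisomeric alkene can form, because the alkylpalladium intermediate has β-hydrogens only on the new benzylic carbon, and syn elimination from it strongly favours the E-alkene.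

## Further compounds

F1 | step 7 | (E)-6-(3-hydroxyprop-1-en-1-yl)-7-methoxy-2H-chromen-2-one | COc1cc2oc(=O)ccc2cc1/C=C/CO
F2 | step 7 | 5-methylhex-5-enoic acid | OC(=O)CCCC(C)=C
F3 | step 7 | (E)-3-(7-methoxy-2-oxo-2H-chromen-6-yl)prop-2-en-1-yl 5-methylhex-5-enoate | COc1cc2oc(=O)ccc2cc1/C=C/COC(=O)CCCC(C)=C
F4 | step 7 | (2S,3S)-3-(7-methoxy-2-oxo-2H-chromen-6-yl)-2-(3-methylbut-3-en-1-yl)pent-4-enoic acid | COc1cc2oc(=O)ccc2cc1[C@@H](C=C)[C@@H](C(O)=O)CCC(C)=C
F5 | step 7 | (1S,2S)-2-(7-methoxy-2-oxo-2H-chromen-6-yl)-4-methylcyclohex-3-ene-1-carboxylic acid | COc1cc2oc(=O)ccc2cc1[C@H]1C=C(C)CC[C@@H]1C(O)=O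
F6 | step 7 | 6-[(1S,6S)-6-(hydroxymethyl)-3-methylcyclohex-2-en-1-yl]-7-methoxy-2H-chromen-2-one | COc1cc2oc(=O)ccc2cc1[C@H]1C=C(C)CC[C@@H]1CO
F7 | step 9 | racemic ethyl 2,5-dimethylhex-5-enoate | CCOC(=O)C(C)CCC(C)=C
F8 | step 9 | racemic 2,5-dimethylhex-5-enal | O=CC(C)CCC(C)=C
F9 | step 9 | (2R,3R)-3-(7-methoxy-2-oxo-2H-chromen-6-yl)-2-methyl-2-(3-methylbut-3-en-1-yl)pent-4-enal | COc1cc2oc(=O)ccc2cc1[C@@H](C=C)[C@](C)(C=O)CCC(C)=C
F10 | step 15 | 6-[(1S,6S)-6-ethenyl-3,6-dimethylcyclohex-2-en-1-yl]-7-methoxy-2H-chromen-2-one | COc1cc2oc(=O)ccc2cc1[C@H]1C=C(C)CC[C@@]1(C)C=C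
F11 | step 15 | 7-hydroxy-8-iodo-2H-chromen-2-one | Oc1ccc2ccc(=O)oc2c1I
F12 | step 15 | 8-iodo-7-methoxy-2H-chromen-2-one | COc1ccc2ccc(=O)oc2c1I
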